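Autumn is charged with 0.99 M of Q and 5.3 mol% of L, dusk with the same Q and 1.2 mol% of L, and both are read at 3.0 d.

| setting | south | north | autumn | dusk |
|---|---|---|---|---|
| Q | 0.99 M | 0.99 M | 0.99 M | 0.99 M |
| L | 1.4 mol% | 8 mol% | 5.3 mol% | 1.2 mol% |
| remark | run made earlier | run made earlier |  |  |
| time |  |  | 3.0 d | 3.0 d |

| south: time / d | south: D / % | north: time / d | north: D / % |
|---|---|---|---|
| 0.417 | 14.2 | 0.167 | 13.4 |
| 0.833 | 34.0 | 0.500 | 54.6 |
| 1.25 | 51.3 | 0.833 | 78.9 |
| 1.67 | 66.0 | 1.25 | 91.5 |
| 2.00 | 74.7 | 1.67 | 97.2 |
| 2.50 | 83.4 | 2.50 | 98.7 |
| 3.00 | 88.9 | 3.00 | 98.5 |

(standard deviation of a reading: 0.5 percentage points)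

- the average divides the monomer in chains by the number of chains begun, living and dead together
- what was read earlier has a scatter of 0.5 percentage points, one standard deviation
- the earlier runs do not show the number of chains; that part of a forecast is a guess

- which of the two ends with the longer chains by the average number of monomer units in a chain (chains begun, living or dead) ("neither" if they lie within 10%) (autumn / dusk / neither)
- average number of monomer units in a chain (chains begun, living or dead) at the end, autumn
- average number of monomer units in a chain (chains begun, living or dead) at the end, dusk

I fold each flask into one dimensionless number, the turnover number T: the fraction of Q turned into D, divided by the loading of L, which is the moles of Q turned over per mole of L charged. The conversion comes from the runs. At 0.833 d, north has reached 78.9% and south 34.0%, so more L gives a faster rise. Autumn lies between them in L, and I take north's final 98.5% as its conversion, which gives T = 18.6. Dusk has less L than south, so south's final 88.9% is a slightly high stand-in, and T = 74.1.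

T is the chain length (number-average degree of polymerisation) if each L begins one chain. If some L begins none, the chains are longer, so T is a floor on the length. Dusk's T is 3.99 times autumn's, far outside the 10% margin, and I commit to dusk. The order stands unless the share of L that begins chains differs between the flasks by about that factor. For the lengths themselves one number is not enough, because the runs do not show that share.

The forecast gives dusk, with 37 for autumn and 140 for dusk, and says “The number of chains is a guess”.

The longer chains stand in dusk, with 38.8 in autumn and 88.5 in dusk.

    Q + L → X + D (k = 0.0840 M⁻¹ h⁻¹)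
    Q + X → D + X, rate k2*[X]*[Q] (k = 3.30 M⁻¹ h⁻¹)
    L + D → Z (k = 0.0120 M⁻¹ h⁻¹)
    2 L → E (k = 1.10 M⁻¹ h⁻¹)

T divided by the length gives the share of charged L that began a chain; with autumn's own D of 99.3%, its T moves from 18.6 to 18.7 and the share is 48.3%, and with dusk's own D of 85.7% the share in dusk is 80.7%. In dusk at 1.14 d, Q + X → D + X uses Q 250 times as fast as Q + L → X + D. In dusk at 3.00 d the half-life of Q is 0.91 d by Q + X → D + X and 1200 d by Q + L → X + D. Dusk read at 0.833 d holds D 30.5%, so T = 25.4, and its length is 37.3.

All runs stem from a simulated flask for substances that don't exist; the scatter is artificial.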